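Assumption: cembrane numbering is used (C1 carries the lactone α-carbon C15, C2 the lactone oxygen, C16 is the lactone carbonyl, C17 the exocyclic methylene). The target SMILES is read as 1S,2S,7S,8S,11S with 3E and 12Z alkenes and a cis-fused lactone.

## The problem

The target is a 14-membered carbocycle (C1–C14) bridged twice: a cis-fused α-methylene-γ-butyrolactone spans C1/C2, and a 1,2-dioxane (C8, C9, C10, C11 and two oxygens) spans C8 and C11. Of the five stereocenters, C7 (secondary acetate) and C8 (quaternary, peroxide-bearing) are contiguous and can be set together from one trisubstituted alkene by reagent control. C11 lies 1,4 to C8 across the dioxane and can be controlled from C8 through a six-membered transition state. C1 and C2 are remote from this triad, so only their mutual cis relationship is easy to secure; their sense relative to the dioxane must come from the conformation of the closing macrocycle. The O–O bond will not survive strongly reducing metals, phosphines, hydrogenation catalysts or organolithium reagents. The C11–H bond, flanked by a peroxide oxygen and the Z-configured C12=C13 alkene, invites base-induced Kornblum–DeLaMare fragmentation, and the α-methylene lactone and the C7 acetate restrict nucleophiles and hydrides further. The peroxide must therefore enter when the carbon chains are complete, and the steps after it must be few and mild. The feature that allows this is the dioxane itself: C11 is a secondary carbon bound to a peroxide oxygen and a Z-alkenyl group, which is an aldehyde-derived peroxycarbenium carbon in disguise. It is joined to the quaternary C8 by the two-carbon unit C9–C10, which can be a Z-vinylsilane on C8 held to C11 through the O–O bond.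

## Retrosynthesis

**Lactone and carbocycle (32 ⇒ 30).** The C1–C2 bond and the lactone C–O bond are cut together. Target 32 is the lactone of hydroxy ester 31, which arises by intramolecular Barbier-type allylation of the C2 enal by the 2-(bromomethyl)enoate of 30. Closing at C3=C4 by metathesis would give no control over the E trisubstituted geometry, and closing at a peroxide C–O bond leaves the hardest bond to the end. This cut forms the ring, both remaining stereocenters and the α-methylene lactone at once, and leaves an open chain that carries only the C7/C8/C11 triad. The forward step must give the syn adduct (cis lactone), choose the correct face relative to the distant dioxane, and use a metal that spares the O–O bond.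

**End groups (30 ⇒ 26).** No skeletal bond is cut. Bromide 30 comes through mesylate 29 from hydroxy enal 28, which comes from diol 27, and 27 from bis-silyl ether 26. The two primary allylic alcohols of 27 need no separate protecting groups because MnO2 should oxidise only the one on the electron-rich C3=C4 alkene. All reagents must be non-basic and free of phosphines.

**Ring alkene (26 ⇒ 25).** The C9–C10 single bond is returned to a cis double bond. Dioxane 26 comes from 3,6-dihydro-1,2-dioxine 25 by diimide, the reduction that saturates a C=C bond without touching O–O. The ring alkene is the only disubstituted one in 25, which should make it the fastest.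

**Dioxine ring (25 ⇒ 24), the key disconnection.** The C10–C11 bond is cut. C11 becomes a peroxycarbenium carbon generated from the mixed methyl peroxyacetal 24, and C10 becomes the silicon-bearing carbon of a Z-vinylsilane on C8. Cutting O–C11 or O–C8 instead would require a second stereoselective C–O bond at a secondary allylic or a quaternary carbon. The chosen cut lets the C8–O bond be made earlier by stereospecific epoxide opening and lets C8 set C11. Precursor 24 is acyclic, and its acetal centre needs no control.

**Peroxyacetal (24 ⇒ 16 + 23).** The C11–O(peroxide) bond is cut by acetal exchange between hydroperoxide 16 and dimethyl acetal 23. This is the convergent point: 16 carries C2–C10 with both early stereocenters, and the achiral 23 carries C11–C14, C1 and the three lactone carbons. The exchange must stop at the mono-peroxide stage and must not isomerise the Z alkene.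

**Hydroperoxide (16 ⇒ 13 ⇒ 12).** The acetate of 16 is traced through silyl peroxides 15 and 14 to hydroxy hydroperoxide 13. The C8–O bond of 13 is cut: H2O2 opens epoxide 12 at the tertiary allylic carbon with inversion, and the epoxide oxygen stays on C7. One epoxide thus encodes both C7 and C8.

**Vinylsilane (12 ⇒ 11 ⇒ 9 ⇒ 8).** The C10–Si bond comes from trans-hydrosilylation of alkyne 11. C10 comes from one-carbon homologation of epoxy aldehyde 9, which is the oxidation product of epoxy alcohol 8. The free hydroxyl is kept until after the epoxidation because it is what directs it.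

**Epoxide and Z alkene (8 ⇒ 7 ⇒ 6 ⇒ 4 + 5).** The epoxide of 8 comes from Z-allylic alcohol 7 by Sharpless asymmetric epoxidation. Alcohol 7 comes from Z-enoate 6, and the C7=C8 bond of 6 is cut to aldehyde 4 and phosphonate 5 (Z-selective Still–Gennari olefination).

**C2–C7 unit (4 ⇒ 3 ⇒ 2 ⇒ 1).** Aldehyde 4 is the cleavage product of epoxide 3, made from silyl ether 2 of geraniol 1. Geraniol supplies C2–C7, the C4 methyl and the 3E alkene ready-made.

**Acetal fragment (23 ⇒ 22 + 18; 22 ⇒ 19 + 20; 18 ⇒ 17).** The C1=C15 bond of 23 is cut by cross-metathesis to diene 22 and acrylate 18 (from alcohol 17). The Z-configured C12=C13 bond of 22 is cut by Wittig reaction to ylide 21 (from salt 19) and ketone 20. This delivers the Z-enal directly as its acetal.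

## Roads not taken

**Alternative 1:** The cut is at both C–O bonds of the dioxane on the finished macrocycle. In the forward step anhydrous H2O2 with MoO2(acac)2 would open a cis C7–C8 epoxide at C8 with inversion, and the new hydroperoxide would add across the ring to a C11 ketone to give the bridged peroxyhemiketal A1.
- Merits: the peroxide appears last, so the whole skeleton, lactone included, can be built without restriction. C7 and C8 come from one stereospecific opening. In the number of peroxide-bearing intermediates this road is clearly better than the chosen plan, which carries the O–O bond through seven steps and a metal-mediated ring closure.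
- Weak points: A1 has a hydroxyl at C11 where the target has hydrogen. A bridged peroxyhemiketal carbon would still have to be reduced to C–H with the correct configuration beside a Z-alkene and an α-methylene lactone. The epoxide must be placed on one of three trisubstituted alkenes of a macrocycle with no directing group. H2O2 can also add in conjugate fashion to the enone or the methylene lactone, and the C7 hydroxyl competes for the ketone.
- Comparison: the chosen plan makes C11 at the correct oxidation level with induction from C8 and sets C7/C8 on an open-chain allylic alcohol. It pays with an unprecedented C–C bond formation and a peroxide-tolerant end game.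

**Alternative 2:** The cut is at C3/C4, with an alkyne standing in for the E alkene. In the forward step the hexavalent molybdenum alkylidyne Mo(≡CC6H4OMe-4)(OSiPh3)3 would join two methyl-capped alkyne termini and close the 14-membered cycloalkyne A2.
- Merits: alkyne metathesis is among the most dependable closures for rings of this size and has no E/Z issue at the closing bond. All stereocenters would be set beforehand on open chains by reagent control. In ring-closure reliability and in control of C1/C2 this road is better than the indium closure used here.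
- Weak points: A2 contains no peroxide; C8 and C11 are only oxygenated. The O–O bridge would still need two substitutions, one at a quaternary carbon, so the hardest problem is postponed. The alkyne must then be turned regioselectively into the E trisubstituted alkene with the C4 methyl. Four protecting groups and the lactone oxidation state remain to be handled.
- Comparison: the chosen plan forms the peroxide ring in its central step and uses few protecting groups, but it has nothing as reliable as alkyne metathesis for the macrocycle.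

**Alternative 3:** The cut is at C9–C10 by a retro-Claisen that contracts the ring to a 12-membered lactone. In the forward step methylenation of the lactone carbonyl (for example with Cp2TiMe2) and heating would trigger a [3,3] shift that forms C9–C10 and gives the 14-membered enone A3.
- Merits: the large ring comes from an easier macrolactonisation plus a concerted, atom-economical expansion. In ring construction this road is more elegant than the chosen one.
- Weak points: A3 has none of the C7, C8 and C11 stereocenters. It needs an enantioselective epoxidation of C7=C8 among three trisubstituted alkenes and an enone, followed by the same peroxyhemiketal reduction problem as alternative 1. The Z-enone must survive methylenation and heat, and the C7=C8 geometry depends on a macrocyclic chair/boat preference.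
- Comparison: the chosen plan sets C7/C8 by a directed epoxidation and C11 in the key step. Against the elegance of the ring expansion it sets stereochemical certainty at the peroxide.

Key step: step 17

## Route

Step 1
Reactants: 1 geraniol
Product: 2 tert-butyl{[(2E)-3,7-dimethylocta-2,6-dien-1-yl]oxy}diphenylsilane
Conditions: t-BuPh2SiCl, imidazole, CH2Cl2, 0 °C to rt
Reagents that add atoms: tert-butyl(chloro)diphenylsilane, CC(C)(C)[Si](Cl)(c1ccccc1)c1ccccc1
Why: Routine silylation of a primary allylic alcohol; the bulky silyl ether survives periodic acid, base, hydride and the later peroxide chemistry and screens the C3=C4 alkene in step 2.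

Step 2
Reactants: 2 tert-butyl{[(2E)-3,7-dimethylocta-2,6-dien-1-yl]oxy}diphenylsilane
Product: 3 tert-butyl{[(2E)-5-(3,3-dimethyloxiran-2-yl)-3-methylpent-2-en-1-yl]oxy}diphenylsilane (racemic oxirane)
Conditions: mCPBA (1 equiv), CH2Cl2, −20 °C
Reagents that add atoms: 3-chloroperoxybenzoic acid, OOC(=O)c1cccc(Cl)c1
Why: Prilezhaev epoxidation; the terminal trisubstituted alkene is more electron-rich than the C3=C4 alkene (deactivated by the allylic oxygen, screened by the silyl group), and the new stereocenter is irrelevant because the epoxide is cleaved in step 3.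

Step 3
Reactants: 3 tert-butyl{[(2E)-5-(3,3-dimethyloxiran-2-yl)-3-methylpent-2-en-1-yl]oxy}diphenylsilane
Product: 4 (4E)-6-[(tert-butyldiphenylsilyl)oxy]-4-methylhex-4-enal
Conditions: H5IO6, THF–H2O, 0 °C
Reagents that add atoms: none
Why: Periodic acid hydrolyses the epoxide and cleaves the diol in one flask (epoxide–periodate cleavage), the standard way to this aldehyde from geranyl derivatives; acetone is lost.

Step 4
Reactants: 4 (4E)-6-[(tert-butyldiphenylsilyl)oxy]-4-methylhex-4-enal; 5 ethyl 2-[bis(2,2,2-trifluoroethoxy)phosphoryl]propanoate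
Product: 6 ethyl (2Z,6E)-8-[(tert-butyldiphenylsilyl)oxy]-2,6-dimethylocta-2,6-dienoate
Conditions: KN(SiMe3)2, 18-crown-6, THF, −78 °C
Reagents that add atoms: none
Why: Still–Gennari olefination; the electron-poor phosphonate under dissociating conditions eliminates from the kinetic adduct and gives the Z-2-methyl-2-enoate, which places the future C9 cis to the C6 chain as the epoxide stereochemistry requires.

Step 5
Reactants: 6 ethyl (2Z,6E)-8-[(tert-butyldiphenylsilyl)oxy]-2,6-dimethylocta-2,6-dienoate
Product: 7 (2Z,6E)-8-[(tert-butyldiphenylsilyl)oxy]-2,6-dimethylocta-2,6-dien-1-ol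
Conditions: i-Bu2AlH, CH2Cl2, −78 °C
Reagents that add atoms: none
Why: 1,2-Reduction of the enoate to the allylic alcohol with retention of alkene geometry; the silyl ether is inert.

Step 6
Reactants: 7 (2Z,6E)-8-[(tert-butyldiphenylsilyl)oxy]-2,6-dimethylocta-2,6-dien-1-ol
Product: 8 [(2R,3S)-3-{(3E)-5-[(tert-butyldiphenylsilyl)oxy]-3-methylpent-3-en-1-yl}-2-methyloxiran-2-yl]methanol
Conditions: Ti(Oi-Pr)4 (cat.), D-(−)-diisopropyl tartrate (cat.), t-BuOOH, 4 Å molecular sieves, CH2Cl2, −20 °C
Reagents that add atoms: tert-butyl hydroperoxide, CC(C)(C)OO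
Why: Sharpless asymmetric epoxidation; only the alkene of the free allylic alcohol reacts, and the D-(−)-tartrate delivers oxygen to the face that gives the (2R,3S)-epoxy alcohol, fixing C7 (S) and the C8 configuration that inversion in step 10 turns into S. Z-substituted allylic alcohols are the least selective class, so enantiomeric purity should be checked and if necessary raised at this stage.

Step 7
Reactants: 8 [(2R,3S)-3-{(3E)-5-[(tert-butyldiphenylsilyl)oxy]-3-methylpent-3-en-1-yl}-2-methyloxiran-2-yl]methanol
Product: 9 (2S,3S)-3-{(3E)-5-[(tert-butyldiphenylsilyl)oxy]-3-methylpent-3-en-1-yl}-2-methyloxirane-2-carbaldehyde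
Conditions: Dess–Martin periodinane, pyridine, CH2Cl2, 0 °C
Reagents that add atoms: none
Why: Buffered Dess–Martin oxidation; the α-carbon is quaternary, so the epoxy aldehyde cannot epimerise (the descriptor change at that carbon is a priority change only).

Step 8
Reactants: 9 (2S,3S)-3-{(3E)-5-[(tert-butyldiphenylsilyl)oxy]-3-methylpent-3-en-1-yl}-2-methyloxirane-2-carbaldehyde; 10 dimethyl (1-diazo-2-oxopropyl)phosphonate
Product: 11 tert-butyl({(2E)-5-[(2S,3R)-3-ethynyl-3-methyloxiran-2-yl]-3-methylpent-2-en-1-yl}oxy)diphenylsilane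
Conditions: K2CO3, MeOH, 0 °C to rt
Reagents that add atoms: none
Why: Seyferth–Gilbert homologation in the Ohira–Bestmann variant; mild carbonate/methanol conditions turn the non-enolisable aldehyde into the terminal alkyne (C10) without opening the epoxide.

Step 9
Reactants: 11 tert-butyl({(2E)-5-[(2S,3R)-3-ethynyl-3-methyloxiran-2-yl]-3-methylpent-2-en-1-yl}oxy)diphenylsilane
Product: 12 tert-butyl{[(2E)-3-methyl-5-{(2S,3R)-3-methyl-3-[(Z)-2-(triethylsilyl)ethenyl]oxiran-2-yl}pent-2-en-1-yl]oxy}diphenylsilane
Conditions: Et3SiH, [RuCl2(p-cymene)]2 (cat.), CH2Cl2, 40 °C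
Reagents that add atoms: triethylsilane, CC[SiH](CC)CC
Why: Ruthenium-catalysed trans-hydrosilylation of a terminal alkyne, which with this arene ruthenium chloride dimer gives the β-(Z)-vinylsilane; Z geometry is what the ipso cyclisation of step 17 needs, and triethylsilyl in place of trimethylsilyl is a spectator choice.

Step 10
Reactants: 12 tert-butyl{[(2E)-3-methyl-5-{(2S,3R)-3-methyl-3-[(Z)-2-(triethylsilyl)ethenyl]oxiran-2-yl}pent-2-en-1-yl]oxy}diphenylsilane
Product: 13 (1Z,3S,4S,7E)-9-[(tert-butyldiphenylsilyl)oxy]-3-hydroperoxy-3,7-dimethyl-1-(triethylsilyl)nona-1,7-dien-4-ol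
Conditions: H2O2 (anhydrous, in Et2O), MoO2(acac)2 (cat.), 0 °C to rt
Reagents that add atoms: hydrogen peroxide, OO
Why: Molybdenum-catalysed perhydrolysis of an epoxide; H2O2 attacks the tertiary, allylically activated C8 with inversion and leaves the C7–O bond intact, giving the β-hydroxy hydroperoxide (7S,8S). Attack at C10 is disfavoured because it would place charge α to silicon; the outcome rests on the opening staying SN2-like at this tertiary allylic carbon.

Step 11
Reactants: 13 (1Z,3S,4S,7E)-9-[(tert-butyldiphenylsilyl)oxy]-3-hydroperoxy-3,7-dimethyl-1-(triethylsilyl)nona-1,7-dien-4-ol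
Product: 15 (1Z,3S,4S,7E)-9-[(tert-butyldiphenylsilyl)oxy]-3,7-dimethyl-1-(triethylsilyl)-3-[(triethylsilyl)peroxy]nona-1,7-dien-4-yl acetate, via triethylsilyl peroxide alcohol 14 (not isolated)
Conditions: Et3SiCl (1 equiv), imidazole, DMF, −30 °C; then Ac2O, DMAP, 0 °C
Reagents that add atoms: chlorotriethylsilane, CC[Si](Cl)(CC)CC; acetic anhydride, CC(=O)OC(C)=O
Why: A hydroperoxide (more acidic, α-effect nucleophile) should be silylated well before a hindered secondary alcohol next to a quaternary carbon, so one equivalent of chlorosilane caps the OOH; DMAP-catalysed acetylation then takes the C7 hydroxyl, which avoids a perester and removes the free β-hydroxyl that would give a 1,2,4-trioxane in step 16.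

Step 12
Reactants: 15 (1Z,3S,4S,7E)-9-[(tert-butyldiphenylsilyl)oxy]-3,7-dimethyl-1-(triethylsilyl)-3-[(triethylsilyl)peroxy]nona-1,7-dien-4-yl acetate
Product: 16 (1Z,3S,4S,7E)-9-[(tert-butyldiphenylsilyl)oxy]-3-hydroperoxy-3,7-dimethyl-1-(triethylsilyl)nona-1,7-dien-4-yl acetate
Conditions: HF·pyridine, pyridine, THF, 0 °C
Reagents that add atoms: none
Why: The Si–OO bond is far more labile than the silyl ether and the vinylsilane, so buffered fluoride at 0 °C frees the hydroperoxide selectively; the ester is thermodynamically preferred over the perester, so acetyl migration to the peroxide is not expected.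

Step 13
Reactants: 17 methyl 2-(hydroxymethyl)prop-2-enoate
Product: 18 methyl 2-({[tert-butyl(dimethyl)silyl]oxy}methyl)prop-2-enoate
Conditions: t-BuMe2SiCl, imidazole, CH2Cl2, 0 °C to rt
Reagents that add atoms: tert-butyl(chloro)dimethylsilane, CC(C)(C)[Si](C)(C)Cl
Why: Routine silylation; the ether masks the allylic alcohol that becomes the bromide in step 21 and is small enough for the metathesis of step 15.

Step 14
Reactants: 19 (but-3-en-1-yl)triphenylphosphonium bromide; 20 1,1-dimethoxypropan-2-one
Product: 22 (4Z)-6,6-dimethoxy-5-methylhexa-1,4-diene, via but-3-enylidene(triphenyl)phosphorane 21 (not isolated)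
Conditions: NaN(SiMe3)2, THF, −78 °C to rt
Reagents that add atoms: none
Why: Salt-free Wittig reaction of a non-stabilised ylide with an α-oxygenated methyl ketone, a substrate class that gives the trisubstituted alkene with the oxygen-bearing carbon cis to the new chain (Z); the Z-enal is obtained directly as its acetal and is never exposed as the isomerisation-prone free aldehyde.

Step 15
Reactants: 22 (4Z)-6,6-dimethoxy-5-methylhexa-1,4-diene; 18 methyl 2-({[tert-butyl(dimethyl)silyl]oxy}methyl)prop-2-enoate
Product: 23 methyl (2E,5Z)-2-({[tert-butyl(dimethyl)silyl]oxy}methyl)-7,7-dimethoxy-6-methylhepta-2,5-dienoate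
Conditions: second-generation Grubbs catalyst (H2IMes)(PCy3)Cl2Ru=CHPh (cat.), excess 18, CH2Cl2, 40 °C
Reagents that add atoms: none
Why: Olefin cross-metathesis of a terminal alkene with a 2-substituted acrylate (as with methacrylates); the acrylate does not homodimerise, ethene is lost, the enoate forms with the chain trans to the ester, and the trisubstituted C12=C13 alkene is inert to the catalyst.

Step 16
Reactants: 16 (1Z,3S,4S,7E)-9-[(tert-butyldiphenylsilyl)oxy]-3-hydroperoxy-3,7-dimethyl-1-(triethylsilyl)nona-1,7-dien-4-yl acetate; 23 methyl (2E,5Z)-2-({[tert-butyl(dimethyl)silyl]oxy}methyl)-7,7-dimethoxy-6-methylhepta-2,5-dienoate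
Product: 24 methyl (2E,5Z)-7-{[(1Z,3S,4S,7E)-4-(acetyloxy)-9-[(tert-butyldiphenylsilyl)oxy]-3,7-dimethyl-1-(triethylsilyl)nona-1,7-dien-3-yl]peroxy}-2-({[tert-butyl(dimethyl)silyl]oxy}methyl)-7-methoxy-6-methylhepta-2,5-dienoate (both epimers at the acetal carbon)
Conditions: PPTS (cat.), excess 23, 4 Å molecular sieves, CH2Cl2, 0 °C
Reagents that add atoms: none
Why: Acid-catalysed acetal exchange; the conjugated dimethyl acetal ionises under pyridinium catalysis and the hydroperoxide, the best nucleophile present, captures the oxocarbenium ion. Excess acetal and sieves that take up methanol hold the exchange at the mono-peroxide stage, and the epimer mixture at C11 is inconsequential.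

Step 17
Reactants: 24 methyl (2E,5Z)-7-{[(1Z,3S,4S,7E)-4-(acetyloxy)-9-[(tert-butyldiphenylsilyl)oxy]-3,7-dimethyl-1-(triethylsilyl)nona-1,7-dien-3-yl]peroxy}-2-({[tert-butyl(dimethyl)silyl]oxy}methyl)-7-methoxy-6-methylhepta-2,5-dienoate
Product: 25 methyl (2E,5Z)-6-[(3S,6S)-6-{(1S,4E)-1-(acetyloxy)-6-[(tert-butyldiphenylsilyl)oxy]-4-methylhex-4-en-1-yl}-6-methyl-3,6-dihydro-1,2-dioxin-3-yl]-2-({[tert-butyl(dimethyl)silyl]oxy}methyl)hepta-2,5-dienoate
Conditions: Me3SiOTf, 2,6-di-tert-butyl-4-methylpyridine, CH2Cl2, −78 °C
Reagents that add atoms: none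
Why: Proposed new method: Me3SiOTf should remove the methoxy group of 24 (the ether-type oxygen is the more basic acetal oxygen) to give an E-configured peroxycarbenium ion conjugated with the Z-C12=C13 alkene; C10 of the Z-vinylsilane then attacks C11 ipso to silicon, and the β-silyl cation at C9 loses the silyl group to leave the cis ring alkene C9=C10. The closest known reaction types are vinylsilane-terminated oxocarbenium (Prins-type) cyclisations to dihydropyrans and Lewis acid additions of allylsilanes to peroxycarbenium ions; the combination across an O–O tether has not been shown. The single ring is closed in a 6-endo mode with respect to the vinylsilane through a chair-like transition state. C11 is the only new stereocenter and is controlled by C8: the C7 chain on C8 and the alkenyl group on C11 both sit equatorial with the C8 methyl axial, which gives the 3,6-trans (11S) isomer from either acetal epimer. Z geometry of the vinylsilane is required for ipso substitution with retention, and the β-silicon effect directs attack to C10 and not C9. The step needs loss of methoxide and not of the peroxide, no O–O heterolysis, no E/Z leakage at C12=C13 in the alkoxyallyl cation and no proton loss from C14; low temperature, the non-nucleophilic counter-ion, the hindered pyridine as proton trap and the fast six-membered closure are relied on for this. The oxonia-Cope scrambling that erodes ordinary Prins closures is shut off because it would have to expel an O=O fragment.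

Step 18
Reactants: 25 methyl (2E,5Z)-6-[(3S,6S)-6-{(1S,4E)-1-(acetyloxy)-6-[(tert-butyldiphenylsilyl)oxy]-4-methylhex-4-en-1-yl}-6-methyl-3,6-dihydro-1,2-dioxin-3-yl]-2-({[tert-butyl(dimethyl)silyl]oxy}methyl)hepta-2,5-dienoate
Product: 26 methyl (2E,5Z)-6-[(3S,6S)-6-{(1S,4E)-1-(acetyloxy)-6-[(tert-butyldiphenylsilyl)oxy]-4-methylhex-4-en-1-yl}-6-methyl-1,2-dioxan-3-yl]-2-({[tert-butyl(dimethyl)silyl]oxy}methyl)hepta-2,5-dienoate
Conditions: KO2CN=NCO2K, AcOH, MeOH–CH2Cl2, 0 °C
Reagents that add atoms: none
Why: Diimide reduction; concerted syn transfer of H2 to the cis-disubstituted ring alkene, which should react well before the three trisubstituted alkenes, with no effect on the O–O bond, and the acidic medium protects the base-labile dihydrodioxine from Kornblum–DeLaMare fragmentation.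

Step 19
Reactants: 26 methyl (2E,5Z)-6-[(3S,6S)-6-{(1S,4E)-1-(acetyloxy)-6-[(tert-butyldiphenylsilyl)oxy]-4-methylhex-4-en-1-yl}-6-methyl-1,2-dioxan-3-yl]-2-({[tert-butyl(dimethyl)silyl]oxy}methyl)hepta-2,5-dienoate
Product: 27 methyl (2E,5Z)-6-{(3S,6S)-6-[(1S,4E)-1-(acetyloxy)-6-hydroxy-4-methylhex-4-en-1-yl]-6-methyl-1,2-dioxan-3-yl}-2-(hydroxymethyl)hepta-2,5-dienoate
Conditions: HF·pyridine, pyridine, THF, 0 °C to rt
Reagents that add atoms: none
Why: Fluoride cleavage of both primary silyl ethers under buffered, non-basic conditions that spare the acetate, the methyl ester and the peroxide.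

Step 20
Reactants: 27 methyl (2E,5Z)-6-{(3S,6S)-6-[(1S,4E)-1-(acetyloxy)-6-hydroxy-4-methylhex-4-en-1-yl]-6-methyl-1,2-dioxan-3-yl}-2-(hydroxymethyl)hepta-2,5-dienoate
Product: 28 methyl (2E,5Z)-6-{(3S,6S)-6-[(1S,4E)-1-(acetyloxy)-4-methyl-6-oxohex-4-en-1-yl]-6-methyl-1,2-dioxan-3-yl}-2-(hydroxymethyl)hepta-2,5-dienoate
Conditions: MnO2, CH2Cl2, rt
Reagents that add atoms: none
Why: MnO2 oxidises an allylic alcohol on an electron-rich alkene much faster than the hydroxymethyl group on the electron-poor enoate, so only C2 should go to the E-enal; the reagent is neutral and inert to the peroxide.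

Step 21
Reactants: 28 methyl (2E,5Z)-6-{(3S,6S)-6-[(1S,4E)-1-(acetyloxy)-4-methyl-6-oxohex-4-en-1-yl]-6-methyl-1,2-dioxan-3-yl}-2-(hydroxymethyl)hepta-2,5-dienoate
Product: 30 methyl (2Z,5Z)-6-{(3S,6S)-6-[(1S,4E)-1-(acetyloxy)-4-methyl-6-oxohex-4-en-1-yl]-6-methyl-1,2-dioxan-3-yl}-2-(bromomethyl)hepta-2,5-dienoate, via allylic mesylate 29 (not isolated)
Conditions: MsCl, 2,4,6-collidine, LiBr, DMF, 0 °C
Reagents that add atoms: lithium bromide, [Li+].[Br-]
Why: Mesylation in the presence of bromide converts the remaining allylic alcohol through its mesylate into the allylic bromide by SN2 displacement (the descriptor changes from E to Z by priority only); no phosphine is used, and the weak hindered base avoids Kornblum–DeLaMare cleavage at C11.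

Step 22
Reactants: 30 methyl (2Z,5Z)-6-{(3S,6S)-6-[(1S,4E)-1-(acetyloxy)-4-methyl-6-oxohex-4-en-1-yl]-6-methyl-1,2-dioxan-3-yl}-2-(bromomethyl)hepta-2,5-dienoate
Product: 32 (1S,2S,3E,7S,8S,11S,12Z)-7-acetoxy-8,11-epidioxycembra-3,12,15(17)-trien-16,2-olide (CNP0238885.1), via hydroxy ester 31 (not isolated)
Conditions: In powder, THF–H2O, rt, high dilution; then p-TsOH (cat.), CH2Cl2
Reagents that add atoms: none
Why: Intramolecular Barbier-type allylation; zerovalent indium inserts into the allylic C–Br bond and the allylindium adds through its γ-carbon (C1) to the C2 aldehyde via a six-membered chair transition state, closing the 14-membered ring as the syn adduct, which acid lactonises to the cis α-methylene lactone. The cis relationship of C1 and C2 follows from the chair, whereas their 1S,2S sense relies on the conformation imposed by the dioxane and the two trisubstituted alkenes and is not secured by precedent; indium is chosen as a weaker reductant toward dialkyl peroxides than zinc or divalent chromium.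

## Compound list

1 | geraniol, (2E)-3,7-dimethylocta-2,6-dien-1-ol | CC(C)=CCC/C(C)=C/CO | starting material
2 | tert-butyl{[(2E)-3,7-dimethylocta-2,6-dien-1-yl]oxy}diphenylsilane | CC(C)=CCC/C(C)=C/CO[Si](c1ccccc1)(c1ccccc1)C(C)(C)C | intermediate
3 | tert-butyl{[(2E)-5-(3,3-dimethyloxiran-2-yl)-3-methylpent-2-en-1-yl]oxy}diphenylsilane (racemic oxirane) | CC1(C)OC1CC/C(C)=C/CO[Si](c1ccccc1)(c1ccccc1)C(C)(C)C | intermediate
4 | (4E)-6-[(tert-butyldiphenylsilyl)oxy]-4-methylhex-4-enal | O=CCC/C(C)=C/CO[Si](c1ccccc1)(c1ccccc1)C(C)(C)C | intermediate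
5 | ethyl 2-[bis(2,2,2-trifluoroethoxy)phosphoryl]propanoate | CCOC(=O)C(C)P(=O)(OCC(F)(F)F)OCC(F)(F)F | starting material
6 | ethyl (2Z,6E)-8-[(tert-butyldiphenylsilyl)oxy]-2,6-dimethylocta-2,6-dienoate | CCOC(=O)/C(C)=C\CC/C(C)=C/CO[Si](c1ccccc1)(c1ccccc1)C(C)(C)C | intermediate
7 | (2Z,6E)-8-[(tert-butyldiphenylsilyl)oxy]-2,6-dimethylocta-2,6-dien-1-ol | OC/C(C)=C\CC/C(C)=C/CO[Si](c1ccccc1)(c1ccccc1)C(C)(C)C | intermediate
8 | [(2R,3S)-3-{(3E)-5-[(tert-butyldiphenylsilyl)oxy]-3-methylpent-3-en-1-yl}-2-methyloxiran-2-yl]methanol | OC[C@@]1(C)O[C@H]1CC/C(C)=C/CO[Si](c1ccccc1)(c1ccccc1)C(C)(C)C | intermediate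
9 | (2S,3S)-3-{(3E)-5-[(tert-butyldiphenylsilyl)oxy]-3-methylpent-3-en-1-yl}-2-methyloxirane-2-carbaldehyde | O=C[C@@]1(C)O[C@H]1CC/C(C)=C/CO[Si](c1ccccc1)(c1ccccc1)C(C)(C)C | intermediate
10 | dimethyl (1-diazo-2-oxopropyl)phosphonate | COP(=O)(OC)C(=[N+]=[N-])C(C)=O | starting material
11 | tert-butyl({(2E)-5-[(2S,3R)-3-ethynyl-3-methyloxiran-2-yl]-3-methylpent-2-en-1-yl}oxy)diphenylsilane | C#C[C@@]1(C)O[C@H]1CC/C(C)=C/CO[Si](c1ccccc1)(c1ccccc1)C(C)(C)C | intermediate
12 | tert-butyl{[(2E)-3-methyl-5-{(2S,3R)-3-methyl-3-[(Z)-2-(triethylsilyl)ethenyl]oxiran-2-yl}pent-2-en-1-yl]oxy}diphenylsilane | CC[Si](CC)(CC)/C=C\[C@@]1(C)O[C@H]1CC/C(C)=C/CO[Si](c1ccccc1)(c1ccccc1)C(C)(C)C | intermediate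
13 | (1Z,3S,4S,7E)-9-[(tert-butyldiphenylsilyl)oxy]-3-hydroperoxy-3,7-dimethyl-1-(triethylsilyl)nona-1,7-dien-4-ol | CC[Si](CC)(CC)/C=C\[C@](C)(OO)[C@@H](O)CC/C(C)=C/CO[Si](c1ccccc1)(c1ccccc1)C(C)(C)C | intermediate
14 | (1Z,3S,4S,7E)-9-[(tert-butyldiphenylsilyl)oxy]-3,7-dimethyl-1-(triethylsilyl)-3-[(triethylsilyl)peroxy]nona-1,7-dien-4-ol | CC[Si](CC)(CC)/C=C\[C@](C)(OO[Si](CC)(CC)CC)[C@@H](O)CC/C(C)=C/CO[Si](c1ccccc1)(c1ccccc1)C(C)(C)C | intermediate
15 | (1Z,3S,4S,7E)-9-[(tert-butyldiphenylsilyl)oxy]-3,7-dimethyl-1-(triethylsilyl)-3-[(triethylsilyl)peroxy]nona-1,7-dien-4-yl acetate | CC[Si](CC)(CC)/C=C\[C@](C)(OO[Si](CC)(CC)CC)[C@@H](OC(C)=O)CC/C(C)=C/CO[Si](c1ccccc1)(c1ccccc1)C(C)(C)C | intermediate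
16 | (1Z,3S,4S,7E)-9-[(tert-butyldiphenylsilyl)oxy]-3-hydroperoxy-3,7-dimethyl-1-(triethylsilyl)nona-1,7-dien-4-yl acetate | CC[Si](CC)(CC)/C=C\[C@](C)(OO)[C@@H](OC(C)=O)CC/C(C)=C/CO[Si](c1ccccc1)(c1ccccc1)C(C)(C)C | intermediate
17 | methyl 2-(hydroxymethyl)prop-2-enoate | C=C(CO)C(=O)OC | starting material
18 | methyl 2-({[tert-butyl(dimethyl)silyl]oxy}methyl)prop-2-enoate | C=C(CO[Si](C)(C)C(C)(C)C)C(=O)OC | intermediate
19 | (but-3-en-1-yl)triphenylphosphonium bromide | C=CCC[P+](c1ccccc1)(c1ccccc1)c1ccccc1.[Br-] | starting material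
20 | 1,1-dimethoxypropan-2-one | COC(OC)C(C)=O | starting material
21 | but-3-enylidene(triphenyl)phosphorane | C=CCC=P(c1ccccc1)(c1ccccc1)c1ccccc1 | intermediate
22 | (4Z)-6,6-dimethoxy-5-methylhexa-1,4-diene | C=CC/C=C(/C)C(OC)OC | intermediate
23 | methyl (2E,5Z)-2-({[tert-butyl(dimethyl)silyl]oxy}methyl)-7,7-dimethoxy-6-methylhepta-2,5-dienoate | COC(=O)/C(CO[Si](C)(C)C(C)(C)C)=C/C/C=C(/C)C(OC)OC | intermediate
24 | methyl (2E,5Z)-7-{[(1Z,3S,4S,7E)-4-(acetyloxy)-9-[(tert-butyldiphenylsilyl)oxy]-3,7-dimethyl-1-(triethylsilyl)nona-1,7-dien-3-yl]peroxy}-2-({[tert-butyl(dimethyl)silyl]oxy}methyl)-7-methoxy-6-methylhepta-2,5-dienoate (both acetal epimers) | CC[Si](CC)(CC)/C=C\[C@](C)(OOC(OC)/C(C)=C\C/C=C(\CO[Si](C)(C)C(C)(C)C)C(=O)OC)[C@@H](OC(C)=O)CC/C(C)=C/CO[Si](c1ccccc1)(c1ccccc1)C(C)(C)C | intermediate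
25 | methyl (2E,5Z)-6-[(3S,6S)-6-{(1S,4E)-1-(acetyloxy)-6-[(tert-butyldiphenylsilyl)oxy]-4-methylhex-4-en-1-yl}-6-methyl-3,6-dihydro-1,2-dioxin-3-yl]-2-({[tert-butyl(dimethyl)silyl]oxy}methyl)hepta-2,5-dienoate | CC(=O)O[C@@H](CC/C(C)=C/CO[Si](c1ccccc1)(c1ccccc1)C(C)(C)C)[C@]1(C)C=C[C@H](OO1)/C(C)=C\C/C=C(\CO[Si](C)(C)C(C)(C)C)C(=O)OC | intermediate
26 | methyl (2E,5Z)-6-[(3S,6S)-6-{(1S,4E)-1-(acetyloxy)-6-[(tert-butyldiphenylsilyl)oxy]-4-methylhex-4-en-1-yl}-6-methyl-1,2-dioxan-3-yl]-2-({[tert-butyl(dimethyl)silyl]oxy}methyl)hepta-2,5-dienoate | CC(=O)O[C@@H](CC/C(C)=C/CO[Si](c1ccccc1)(c1ccccc1)C(C)(C)C)[C@]1(C)CC[C@H](OO1)/C(C)=C\C/C=C(\CO[Si](C)(C)C(C)(C)C)C(=O)OC | intermediate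
27 | methyl (2E,5Z)-6-{(3S,6S)-6-[(1S,4E)-1-(acetyloxy)-6-hydroxy-4-methylhex-4-en-1-yl]-6-methyl-1,2-dioxan-3-yl}-2-(hydroxymethyl)hepta-2,5-dienoate | CC(=O)O[C@@H](CC/C(C)=C/CO)[C@]1(C)CC[C@H](OO1)/C(C)=C\C/C=C(\CO)C(=O)OC | intermediate
28 | methyl (2E,5Z)-6-{(3S,6S)-6-[(1S,4E)-1-(acetyloxy)-4-methyl-6-oxohex-4-en-1-yl]-6-methyl-1,2-dioxan-3-yl}-2-(hydroxymethyl)hepta-2,5-dienoate | CC(=O)O[C@@H](CC/C(C)=C/C=O)[C@]1(C)CC[C@H](OO1)/C(C)=C\C/C=C(\CO)C(=O)OC | intermediate
29 | methyl (2E,5Z)-6-{(3S,6S)-6-[(1S,4E)-1-(acetyloxy)-4-methyl-6-oxohex-4-en-1-yl]-6-methyl-1,2-dioxan-3-yl}-2-{[(methylsulfonyl)oxy]methyl}hepta-2,5-dienoate | CC(=O)O[C@@H](CC/C(C)=C/C=O)[C@]1(C)CC[C@H](OO1)/C(C)=C\C/C=C(\COS(C)(=O)=O)C(=O)OC | intermediate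
30 | methyl (2Z,5Z)-6-{(3S,6S)-6-[(1S,4E)-1-(acetyloxy)-4-methyl-6-oxohex-4-en-1-yl]-6-methyl-1,2-dioxan-3-yl}-2-(bromomethyl)hepta-2,5-dienoate | CC(=O)O[C@@H](CC/C(C)=C/C=O)[C@]1(C)CC[C@H](OO1)/C(C)=C\C/C=C(\CBr)C(=O)OC | intermediate
31 | methyl (1S,2S,3E,7S,8S,11S,12Z)-7-acetoxy-8,11-epidioxy-2-hydroxycembra-3,12,15(17)-trien-16-oate (open-lactone hydroxy ester) | O[C@H]1/C=C(\C)CC[C@H](OC(C)=O)[C@]2(C)CC[C@H](OO2)/C(C)=C\C[C@H]1C(=C)C(=O)OC | intermediate
32 | (1S,2S,3E,7S,8S,11S,12Z)-7-acetoxy-8,11-epidioxycembra-3,12,15(17)-trien-16,2-olide (CNP0238885.1) | C=C1C(=O)O[C@H]2/C=C(\C)CC[C@H](OC(C)=O)[C@]3(C)CC[C@H](OO3)/C(C)=C\C[C@@H]12 | target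

## Step count and least certain steps

Total: 22 steps. Longest linear sequence: 19 steps (steps 1–12 and 16–22 from geraniol); steps 13–15 are the three-step branch to acetal 23.

**Step 17 (key step, proposed new method).** The most likely failure is diversion of the peroxycarbenium ion before the vinylsilane closes: O–O heterolysis with migration (Hock/Criegee type), proton loss from C14, protodesilylation, or E/Z scrambling at C12=C13. A peroxide oxygen is a weaker donor than an ether oxygen, so the cation is less stabilised and may live long enough to take these paths. The fallback uses known reaction types only; it sets out from alkyne 11 and acetal 23 and returns to the route at dioxane 26, bypassing steps 9–12 and 16–18.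
- Mild hydrolysis of 23 (oxalic acid on wet silica) gives the Z-enal F1.
- The lithium acetylide of 11 (n-BuLi, THF, −78 °C) adds to F1 to give the propargylic alcohol F2, and MnO2 oxidises it to the ynone F3.
- Diimide (KO2CN=NCO2K, AcOH) saturates the triple bond to the epoxy ketone F4.
- H2O2 with MoO2(acac)2 opens the epoxide at C8 with inversion, and the hydroperoxide closes onto the C11 ketone to give the cyclic peroxyhemiketal F5.
- Et3SiH with BF3·OEt2 at −78 °C reduces the hemiketal carbon through the cyclic peroxycarbenium ion (axial hydride, alkenyl group equatorial) to the C7-hydroxy dioxane F6.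
- Acetylation (Ac2O, DMAP) gives 26.

**Step 22.** The most likely failures are reductive cleavage of the O–O bond by the metal, poor facial selectivity with respect to the distant dioxane (cis lactone of the wrong 1,2-sense), and oligomerisation. The C–Br insertion must outrun electron transfer to the peroxide, and nothing but macrocyclic conformation links C1/C2 to C7/C8/C11. The fallback sets out from bromide 30 and returns at 32. Borylation with B2pin2 and the zerovalent palladium catalyst Pd2(dba)3 in DMSO gives the allylboronate F7. Warming F7 at high dilution (Sc(OTf)3 if needed) effects intramolecular allylboration through a closed chair transition state with no reducing metal present at the ring-closing stage; the geometry of F7 (chain cis to the CH2B group) leads to the syn adduct, which lactonises to 32.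

**Step 11.** The most likely failure is incomplete discrimination between the hydroperoxide and the C7 hydroxyl, with double silylation or acyl transfer to the peroxide oxygen, because both groups are hindered by the quaternary C8. The fallback sets out from 13 and returns at 16. Trimethyl orthoacetate with PPTS ties the two oxygens together as the cyclic orthoacetate F8. Mild aqueous acetic acid then opens F8, and collapse of the hemi-orthoester expels the better leaving group (the hydroperoxide), leaving the acetyl group on the C7 oxygen.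

**Step 9.** The most likely failure is loss of regio- or stereocontrol in the hydrosilylation (α-silyl or E product). The propargylic epoxide oxygen can coordinate ruthenium and the alkyne sits on a quaternary carbon. The fallback sets out from aldehyde 9 and returns at 12. Stork–Zhao olefination (Ph3P=CHI from the iodomethylphosphonium salt and NaN(SiMe3)2, −78 °C) gives the (Z)-vinyl iodide F9. Iodine–lithium exchange (t-BuLi, −78 °C) and quenching with Et3SiCl give 12 with retention of the Z geometry.

## Further compounds

F1 | step 17 | methyl (2E,5Z)-2-({[tert-butyl(dimethyl)silyl]oxy}methyl)-6-methyl-7-oxohepta-2,5-dienoate (Z-enal) | COC(=O)/C(CO[Si](C)(C)C(C)(C)C)=C/C/C=C(/C)C=O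
F2 | step 17 | propargylic alcohol from the acetylide of 11 and F1 (both C11 epimers) | COC(=O)/C(CO[Si](C)(C)C(C)(C)C)=C/C/C=C(/C)C(O)C#C[C@@]1(C)O[C@H]1CC/C(C)=C/CO[Si](c1ccccc1)(c1ccccc1)C(C)(C)C
F3 | step 17 | ynone (C11 ketone, C9≡C10) | COC(=O)/C(CO[Si](C)(C)C(C)(C)C)=C/C/C=C(/C)C(=O)C#C[C@@]1(C)O[C@H]1CC/C(C)=C/CO[Si](c1ccccc1)(c1ccccc1)C(C)(C)C
F4 | step 17 | epoxy ketone (C9–C10 saturated, C7–C8 epoxide, C11 ketone) | COC(=O)/C(CO[Si](C)(C)C(C)(C)C)=C/C/C=C(/C)C(=O)CC[C@@]1(C)O[C@H]1CC/C(C)=C/CO[Si](c1ccccc1)(c1ccccc1)C(C)(C)C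
F5 | step 17 | cyclic peroxyhemiketal (3-hydroxy-1,2-dioxane, both C11 anomers, free C7 hydroxyl) | COC(=O)/C(CO[Si](C)(C)C(C)(C)C)=C/C/C=C(/C)C1(O)CC[C@](C)(OO1)[C@@H](O)CC/C(C)=C/CO[Si](c1ccccc1)(c1ccccc1)C(C)(C)C
F6 | step 17 | (3S,6S)-1,2-dioxane with free C7 hydroxyl (deacetyl 26) | COC(=O)/C(CO[Si](C)(C)C(C)(C)C)=C/C/C=C(/C)[C@@H]1CC[C@](C)(OO1)[C@@H](O)CC/C(C)=C/CO[Si](c1ccccc1)(c1ccccc1)C(C)(C)C
F7 | step 22 | allylboronate (pinacol ester in place of bromide in 30) | CC(=O)O[C@@H](CC/C(C)=C/C=O)[C@]1(C)CC[C@H](OO1)/C(C)=C\C/C=C(\CB2OC(C)(C)C(C)(C)O2)C(=O)OC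
F8 | step 11 | cyclic orthoacetate of 13 (3-methoxy-3-methyl-1,2,4-trioxane, both orthoester epimers) | CC[Si](CC)(CC)/C=C\[C@]1(C)OOC(C)(OC)O[C@H]1CC/C(C)=C/CO[Si](c1ccccc1)(c1ccccc1)C(C)(C)C
F9 | step 9 | (Z)-vinyl iodide, tert-butyl{[(2E)-5-{(2S,3R)-3-[(Z)-2-iodoethenyl]-3-methyloxiran-2-yl}-3-methylpent-2-en-1-yl]oxy}diphenylsilane | I/C=C\[C@@]1(C)O[C@H]1CC/C(C)=C/CO[Si](c1ccccc1)(c1ccccc1)C(C)(C)C
A1 | alternative 1 | bridged bicyclic peroxyhemiketal of the intact macrocycle with free C7 hydroxyl | C=C1C(=O)O[C@H]2/C=C(\C)CC[C@H](O)[C@]3(C)CC[C@](O)(OO3)/C(C)=C\C[C@@H]12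
A2 | alternative 2 | 14-membered cycloalkyne (C3≡C4) with C7/C8 acetonide | C=C(CO[Si](C)(C)C(C)(C)C)[C@H]1[C@@H](O[Si](CC)(CC)CC)C#CCC[C@H]2OC(C)(C)O[C@]2(C)CC[C@H](O[Si](C)(C)C(C)(C)C)/C(C)=C\C1
A3 | alternative 3 | 14-membered cross-conjugated C11 enone with E C7=C8 alkene | C=C(CO[Si](C)(C)C(C)(C)C)[C@H]1[C@@H](O[Si](C)(C)C(C)(C)C)/C=C(\C)CC/C=C(\C)CCC(=O)/C(C)=C\C1
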